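In this flask the coupling partner cannot carry every substrate through to double product, since each substrate would need two of them and the charge falls short of that.

substrate 0.020 M; coupling partner 0.0200 M; time 5.0 h

    coupling partner + mono adduct → double product + by-product (k1 = 0.867 M⁻¹ s⁻¹)
    coupling partner + by-product ⇌ idle adduct, settled at all times (K2 = 117 M⁻¹)
    substrate + coupling partner → mono adduct + by-product (k3 = 0.154 M⁻¹ s⁻¹)

- part of the substrate that has reacted at 5.0 h
- share of the unused coupling partner that is free and not bound as idle adduct, at 5.0 h

Call substrate to mono adduct the first coupling and mono adduct to double product the second. Both consume free coupling partner, so when we divide the second rate by the first, free partner cancels, and with it the clock and the binding into idle adduct. What stays is c(mono adduct) over c(substrate), times S, the second rate constant over the first, 5.63, the selectivity factor.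

Now the ledger of the coupling partner, the limiting reagent, in parts of the substrate charged. Substrate's half-life by the first coupling alone, with the partner as charged, 0.063 h, is shorter than the run, so we close the books when the two coupling entries reach the charge, entering nothing for unused partner, free or bound as idle adduct. The first entry is the reacted share x. The second is x less the mono adduct m, where the ratio gives m = (a − a^S)/(S − 1), with a the substrate left. So x = (partner charge over substrate charge + m)/2. Ignoring m, x is 50.0 %; then m is 10.4 % and x 55.2 %; a second pass gives m 9.44 % and x 54.7 %. With by-product near 0.0200 M at the close, the share of the unused partner that is free comes to 29.9 %.

The forecast, on the ground that “Each partner consumed releases one by-product”, gave 54.8 % and 29.9 %, where our own reckoning stands at 54.7 % and 29.9 %.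

This flask gives 54.8 % of the substrate reacted and 29.9 % of the unused partner free, with 0 % of the coupling partner left against 45 % of the substrate. S also holds early in this flask: at 0.500 h, with substrate at 47.9 %, it gives mono adduct 10.0 %, and the flask holds 10.0 %.

For the neighbour flask with 0.034 M of substrate, the same passes give mono adduct 12.2 %, then x 35.5 % and 35.5 %. That neighbour flask gives 35.5 % of its substrate reacted, with mono adduct 12.1 %.

The rate constants come from no measurement; the run is a simulation.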